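**Retrosynthetic overview**
- The target is (2S)-5,4'-dihydroxy-6,7-dimethoxy-8-prenylflavanone. The end-game is functional-group work only: 4'-OH from 4'-OAc, C8 prenyl from allyl by cross-metathesis, 5-OH from 5-OMe, and C4=O from C4(H)OMe.
- Key disconnection: ring C is cut at C3–C4 and O1–C2 (and at C4–OMe) into a fully substituted salicylaldehyde, trimethyl orthoformate and 4-acetoxystyrene.
- Feature used: the O1–C8a–C4a–C4 chain shared by rings A and C is a 1-oxadiene (an ortho-quinone methide) once C4 is an O-methyl oxocarbenium carbon, and C2–C3 with ring B is a 4-oxystyrene.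
- The aldehyde comes from 3,4,5-trimethoxyphenol by O-allylation, Claisen rearrangement and ortho-formylation. Allyl stands in for prenyl until every acidic and oxidising step is over.
- Ring order: ring A is bought, ring B is bought inside the styrene, and ring C is closed last, in the only ring-forming step, which also sets C2.

Key step: step 4

Assumption: the sense of induction of the chiral acid cannot be predicted for this new reaction; the enantiomer used is whichever a first experiment shows to be the one leading to 2S.

**Step 1**
Reactants: 1 3,4,5-trimethoxyphenol; 2 allyl bromide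
Product: 3 5-(allyloxy)-1,2,3-trimethoxybenzene
Conditions: K2CO3, acetone, reflux
Reagents that add atoms: none
Why: Williamson ether synthesis, in which the phenoxide formed with K2CO3 displaces bromide from the primary allylic halide (SN2) and O-alkylation is favoured in acetone.

**Step 2**
Reactants: 3 5-(allyloxy)-1,2,3-trimethoxybenzene
Product: 4 2-allyl-3,4,5-trimethoxyphenol
Conditions: N,N-diethylaniline, 190 °C
Reagents that add atoms: none
Why: Aromatic Claisen rearrangement, a concerted [3,3]-sigmatropic shift that delivers the allyl group to one of the two equivalent free ortho positions before tautomerisation restores the phenol, so a single regioisomer should form.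

**Step 3**
Reactants: 4 2-allyl-3,4,5-trimethoxyphenol
Product: 5 3-allyl-2-hydroxy-4,5,6-trimethoxybenzaldehyde
Conditions: MgCl2, Et3N, (CH2O)n, MeCN, reflux; then 1 M HCl
Reagents that add atoms: paraformaldehyde (formaldehyde unit), C=O
Why: Magnesium-mediated ortho-formylation (Casnati–Skattebøl), in which the magnesium phenoxide directs formaldehyde to the only unsubstituted ring carbon (ortho to the hydroxyl) and a second formaldehyde oxidises the benzylic alkoxide by hydride transfer to the chelated salicylaldehyde, leaving the allyl group and the methyl ethers untouched.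

**Step 4**
Reactants: 5 3-allyl-2-hydroxy-4,5,6-trimethoxybenzaldehyde; 6 trimethyl orthoformate; 7 4-acetoxystyrene
Product: 10 (2S,4S)-cis-8-allyl-4,5,6,7-tetramethoxy-4'-acetoxyflavan, via dimethyl acetal 8 (not isolated), via oxocarbenium ion 9 (not isolated)
Conditions: imidodiphosphorimidate (IDPi) acid HN[P(=NSO2CF3)(O2C20H10Ar2)]2 (O2C20H10Ar2 = 3,3'-diaryl-1,1'-binaphthalene-2,2'-diolate, Ar = 3,5-(CF3)2C6H3; 5 mol%, antipode that gives 2S), 5 Å MS, CHCl3, −40 °C; Et3N quench; cis isomer isolated by chromatography
Reagents that add atoms: none
Why: Proposed new method: the acid first catalyses acetalisation of 5 by 6 to the dimethyl acetal 8 and then ionises it to the O-methyl oxocarbenium ion 9, the O-protonated form of a 4-methoxy ortho-quinone methide, held by its C8a–OH hydrogen bond as a contact ion pair inside the confined chiral anion; the terminal CH2 of 7 bonds to C4 and the resulting 4-acetoxybenzylic carbon is captured by O1. The closest known reactions are the racemic Lewis-acid three-component union of salicylaldehydes, trimethyl orthoformate and styrenes to cis-4-methoxy-2-arylchromans and chiral Brønsted-acid-controlled [4+2] cycloadditions of ortho-quinone methides formed in situ with styrenes or tethered alkenes; what is new is enantiocontrol of the intermolecular orthoformate variant. Ring C closes as a six-membered ring by an inverse-electron-demand oxa-[4+2] (4π: O1–C8a–C4a–C4; 2π: the vinyl group), either concerted and asynchronous or stepwise with C3–C4 formed before O1–C2. C2 is set by the chiral counteranion, which selects the styrene face in a concerted closure or the C4 face in a stepwise one, and C4 follows under substrate control with aryl and methoxy both pseudo-equatorial (2,4-cis); any trans isomer must be removed before C4 is oxidised, because a trans isomer formed on the stepwise path would carry 2R. Regioselectivity follows styrene polarity (nucleophilic CH2 to the electrophilic C4, cation-stabilising benzylic carbon to O1), and chemoselectivity is secured by the substrate: the allyl side chain is not protonated at −40 °C whereas a prenyl group would cyclise onto the free phenol, and the 4-acetoxy group tempers both cationic polymerisation of 7 and re-ionisation of the new O1–C2 bond.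

**Step 5**
Reactants: 10 (2S,4S)-cis-8-allyl-4,5,6,7-tetramethoxy-4'-acetoxyflavan
Product: 11 (2S)-8-allyl-5,6,7-trimethoxy-4'-acetoxyflavanone
Conditions: DDQ (1.2 equiv), CH2Cl2/pH 7 phosphate buffer (10:1), 0 °C to rt
Reagents that add atoms: water, O
Why: DDQ oxidation of a benzylic methyl ether, in which hydride abstraction from C4–H (alpha to OMe and ortho/para to the 5-OMe, 7-OMe and O1 donors of ring A) gives an oxocarbenium ion that water converts through the hemiketal into the C4 ketone with loss of methanol, while C2–H (benzylic only to the acetoxy-deactivated ring B) and the allyl CH2 (no alpha-oxygen, and less hydridic than the CH2 of a prenyl group, which is why this oxidation precedes the metathesis) should stay intact, so C2 remains 2S.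

**Step 6**
Reactants: 11 (2S)-8-allyl-5,6,7-trimethoxy-4'-acetoxyflavanone
Product: 12 (2S)-8-allyl-5-hydroxy-6,7-dimethoxy-4'-acetoxyflavanone
Conditions: BCl3 (1.5 equiv), CH2Cl2, −78 to 0 °C; then H2O
Reagents that add atoms: none
Why: Chelation-controlled peri-demethylation, in which BCl3 binds the C4 carbonyl and the 5-OMe oxygen, chloride removes that methyl group as chloromethane and the six-membered boron chelate is hydrolysed on work-up, so that with a small excess at low temperature the 6- and 7-methyl ethers, the aryl acetate and the C2 centre (no base, no enolisation) should survive; the step precedes the metathesis because a prenyl group would add HCl.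

**Step 7**
Reactants: 12 (2S)-8-allyl-5-hydroxy-6,7-dimethoxy-4'-acetoxyflavanone
Product: 13 (2S)-5-hydroxy-6,7-dimethoxy-8-prenyl-4'-acetoxyflavanone
Conditions: second-generation Grubbs catalyst (H2IMes)(PCy3)Cl2Ru=CHPh (5 mol%), 2-methyl-2-butene/CH2Cl2, 40 °C, sealed tube
Reagents that add atoms: 2-methyl-2-butene, CC=C(C)C
Why: Olefin cross-metathesis, in which the terminal allyl alkene exchanges its CH2 terminus for the isopropylidene unit of 2-methyl-2-butene (large excess, propene lost), a standard allyl-to-prenyl conversion that tolerates the ketone, the acetate and the hydrogen-bonded 5-OH and does not touch C2.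

**Step 8**
Reactants: 13 (2S)-5-hydroxy-6,7-dimethoxy-8-prenyl-4'-acetoxyflavanone
Product: 14 (2S)-5,4'-dihydroxy-6,7-dimethoxy-8-prenylflavanone
Conditions: NH4OAc (excess), MeOH/H2O (4:1), rt
Reagents that add atoms: none
Why: Buffered transesterification of a phenolic acetate, in which NH4OAc in aqueous methanol cleaves the aryl ester near neutral pH to methyl acetate and the free 4'-phenol, and the absence of a strong base avoids enolate- or 4'-phenoxide-triggered opening of ring C to the chalcone (retro-oxa-Michael), which would racemise C2.

**Compound list**
1 | 3,4,5-trimethoxyphenol | COc1cc(O)cc(OC)c1OC | starting material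
2 | allyl bromide | C=CCBr | starting material
3 | 5-(allyloxy)-1,2,3-trimethoxybenzene | C=CCOc1cc(OC)c(OC)c(OC)c1 | intermediate
4 | 2-allyl-3,4,5-trimethoxyphenol | C=CCc1c(O)cc(OC)c(OC)c1OC | intermediate
5 | 3-allyl-2-hydroxy-4,5,6-trimethoxybenzaldehyde | COc1c(OC)c(C=O)c(O)c(CC=C)c1OC | intermediate
6 | trimethyl orthoformate | COC(OC)OC | starting material
7 | 4-acetoxystyrene (4-vinylphenyl acetate) | C=Cc1ccc(OC(C)=O)cc1 | starting material
8 | 2-allyl-6-(dimethoxymethyl)-3,4,5-trimethoxyphenol (dimethyl acetal of 5, not isolated) | COC(OC)c1c(O)c(CC=C)c(OC)c(OC)c1OC | intermediate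
9 | (3-allyl-2-hydroxy-4,5,6-trimethoxybenzylidene)(methyl)oxonium, cation of the ion pair with the imidodiphosphorimidate anion (not isolated) | C[O+]=Cc1c(O)c(CC=C)c(OC)c(OC)c1OC | intermediate
10 | (2S,4S)-cis-8-allyl-4,5,6,7-tetramethoxy-4'-acetoxyflavan | COc1c(OC)c2c(c(CC=C)c1OC)O[C@H](c1ccc(OC(C)=O)cc1)C[C@@H]2OC | intermediate
11 | (2S)-8-allyl-5,6,7-trimethoxy-4'-acetoxyflavanone | COc1c(OC)c2c(c(CC=C)c1OC)O[C@H](c1ccc(OC(C)=O)cc1)CC2=O | intermediate
12 | (2S)-8-allyl-5-hydroxy-6,7-dimethoxy-4'-acetoxyflavanone | COc1c(O)c2c(c(CC=C)c1OC)O[C@H](c1ccc(OC(C)=O)cc1)CC2=O | intermediate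
13 | (2S)-5-hydroxy-6,7-dimethoxy-8-prenyl-4'-acetoxyflavanone | COc1c(O)c2c(c(CC=C(C)C)c1OC)O[C@H](c1ccc(OC(C)=O)cc1)CC2=O | intermediate
14 | (2S)-5,4'-dihydroxy-6,7-dimethoxy-8-prenylflavanone | COc1c(O)c2c(c(CC=C(C)C)c1OC)O[C@H](c1ccc(O)cc1)CC2=O | target

**Step count and risks**
Total step count: 8. Longest linear sequence: 8 steps (1 to 14).

Steps most likely to fail:

1. Step 4 (new method). The oxocarbenium ion is flanked by two ortho oxygen substituents and strongly donor-stabilised, so turnover inside the confined acid may be slow and reaction outside the chiral pocket may erode facial selectivity. Fallback with known chemistry: starting from 5 (with 6 and 7), the racemic three-component condensation is run with scandium tris(trifluoromethanesulfonate), Sc(OTf)3, in CH2Cl2 at room temperature. It should give the racemic cis-4-methoxyflavan, that is 10 together with its mirror image (2R,4R)-cis-8-allyl-4,5,6,7-tetramethoxy-4'-acetoxyflavan F1. The enantiomers are separated by preparative chromatography on a chiral stationary phase (cellulose tris(3,5-dimethylphenylcarbamate)), the absolute configuration being assigned on a sample carried to the flavanone. The (2S,4S)-enantiomer is 10 and re-enters the route at step 5.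

2. Step 5. Hydride abstraction at the benzylic-allylic CH2 of the C8 side chain may compete with abstraction at C4, or the flavanone may be dehydrogenated further across C2–C3. Fallback without an oxidant of this type: starting from 10, the benzylic methyl ether is exchanged for a hydroxyl group by acid-catalysed solvolysis (pyridinium p-toluenesulfonate, acetone/H2O, 40 °C) through the stabilised C4 cation. This should give (2S)-8-allyl-5,6,7-trimethoxy-4'-acetoxyflavan-4-ol F2 as a mixture at C4, which is of no consequence. Oxidation of the alcohol with Dess–Martin periodinane (NaHCO3, CH2Cl2) then gives 11, where the route is rejoined.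

3. Step 6. Once boron is bound at O5, cleavage of the neighbouring 6-methyl ether may accompany cleavage of the 5-methyl ether. Fallback that turns the selectivity problem around: starting from 11, both ethers are cleaved on purpose with excess BCl3 (CH2Cl2, 0 °C to room temperature) to give (2S)-8-allyl-5,6-dihydroxy-7-methoxy-4'-acetoxyflavanone F3. The free 6-OH is then methylated selectively with trimethylsilyldiazomethane in toluene/MeOH at 0 °C; the 5-OH, hydrogen-bonded to the C4 carbonyl, is expected not to react. This returns the route to 12.

**Further compounds**
F1 | step 4 | (2R,4R)-cis-8-allyl-4,5,6,7-tetramethoxy-4'-acetoxyflavan (formed with 10 as the racemate) | COc1c(OC)c2c(c(CC=C)c1OC)O[C@@H](c1ccc(OC(C)=O)cc1)C[C@H]2OC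
F2 | step 5 | (2S)-8-allyl-5,6,7-trimethoxy-4'-acetoxyflavan-4-ol (mixture at C4) | COc1c(OC)c2c(c(CC=C)c1OC)O[C@H](c1ccc(OC(C)=O)cc1)CC2O
F3 | step 6 | (2S)-8-allyl-5,6-dihydroxy-7-methoxy-4'-acetoxyflavanone | Oc1c(O)c2c(c(CC=C)c1OC)O[C@H](c1ccc(OC(C)=O)cc1)CC2=O
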